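**Target:** 5,7,3',6'-tetrahydroxy-6,8,2'-trimethoxyflavone (20)

## Analysis of the target

Compound 20 is a flavone, in which benzo ring A is fused to the 4-pyranone ring C and the phenyl ring B sits on C2; it has no stereocentre, and the only stereochemical element met on the way is the geometry of an acyclic alkene that disappears when ring C closes. Ring A is fully substituted, with C5–OH, C6–OMe, C7–OH and C8–OMe between the fusion atoms C4a and C8a. Ring B carries 2'-OMe, 3'-OH and 6'-OH, so that C1' lies between two oxygen-bearing carbons. Because the 3'- and 6'-hydroxyls are para to each other, ring B is a hydroquinone that air or base can oxidise to a quinone, and the free tetraphenol should therefore appear only in the last step. The three methyl ethers and the C2=C3 bond must survive whatever sets the four phenols free. The difficulty is twofold: eight oxygens have to be placed and told apart, and the carbon next to ring B is crowded, which slows the classical closures that bring O1 onto a carbon bearing a di-ortho-substituted aryl group. The plan rests on one feature of ring A: drawn as an aryl ether of O1, it comes from the mirror-symmetric diol 15, which has a single ring CH. That CH becomes C4a, it is ortho to O1 and to the C5 hydroxyl and para to the C7 oxygen, and so the C4–C4a bond can be made by acylation without any regiochemical choice.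

## Retrosynthetic reasoning

**20 to 19.** The three O–benzyl bonds at O7, O3' and O6' are cut. Benzyl is chosen because hydrogenolysis is neutral, leaves methyl ethers alone and exposes the hydroquinone of ring B to neither acid nor base. The forward step must cleave three aryl benzyl ethers without saturating C2=C3.

**19 to 17 (through 18).** The C4–C4a bond is cut. Ring C opens to the 3-aryloxy-3-arylacrylic acid 17, in which the acid carbon is the future C4 and the only free carbon of ring A is the future C4a. The cut is placed here because this is the one bond of ring C whose formation cannot go astray on ring A, and because the crowded C2–C1' bond is then already in place instead of being made at the end. The forward reaction must activate the acid mildly enough for three benzyl ethers and an enol ether to survive, and the arene carbon must win over every oxygen nucleophile in the molecule.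

**17 to 16.** The acid is traced back to its methyl ester 16. The ester is needed as the activating group of the alkyne in the preceding addition, and its hydrolysis must not expel the aryloxy group from C2.

**16 to 15 and 10.** The O1–C2 bond is cut, which gives the symmetric diol 15 and the arylpropiolate 10. In 10 the carbon that becomes C2 is sp-hybridised, so the two ortho substituents of ring B flank a linear unit and the phenoxide can approach. Because 15 is symmetric, either hydroxyl gives the same ether, and the hydroxyl left over becomes the C5–OH of the target. The forward reaction must stop at mono-addition, which an excess of the cheaper partner 15 secures.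

**10 to 7 and 8, and 7 to 6.** The ester carbon is cut from the alkyne, and the alkyne is traced to an aldehyde carbon. Dibromo-olefination of 6 and conversion of 7 into acetylide 9, trapped with 8, gives 10 in two operations, with no transition-metal coupling at a di-ortho-substituted aryl halide.

**6 to 5 to 2 to 1.** The C1'–CHO bond is cut next to two oxygens. In the forward sense this is a directed ortho-metalation of 2 at the only CH that lies between two ether oxygens, which gives aryllithium 3 and, after formylation, aldehyde 4. Methoxymethyl ethers are used for this step because benzyl ethers would be deprotonated at the benzylic carbon. They are lost in the acidic work-up to give 5, which is then benzylated to 6. The starting material 1 already holds the full oxygen pattern of ring B.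

**15 to 13 to 12 to 11.** The two C–OH bonds of 15 are traced to the C–Br bonds of 13 through the bis-boronate 14. The symmetry of 11 is kept throughout: after benzylation to 12, the two equivalent positions para to a methoxy group take the bromines, and the untouched carbon between them is the future C4a.

## Alternatives that were turned down

Alternative 1: lactone-tethered direct arylation for the C2–C1' bond.
- Disconnection: the C2–C1' bond is formed last, on a complete chromone. Beforehand the 6'-oxygen of ring B is esterified with a carboxyl group placed on C3, which gives the aryl ester A2, 2-bromo-3-methoxy-4-(methoxymethoxy)phenyl 5,7-bis(benzyloxy)-6,8-dimethoxy-4-oxo-4H-chromene-3-carboxylate.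
- Forward key step: under Pd(OAc)2, PCy3, K2CO3 and pivalic acid, A2 undergoes oxidative addition at C1'–Br, carboxylate-assisted palladation of the chromone C2–H and reductive elimination. C1' is thereby joined to C2 and a six-membered lactone is closed. The product is the lactone-bridged flavone A1, a chromeno[4,3-b]chromene-6,7-dione that carries, in flavone numbering, 5,7-bis(benzyloxy), 6,8-dimethoxy, 2'-methoxy and 3'-methoxymethoxy groups.
- For: the plan attacks the most crowded bond directly and makes the coupling intramolecular. The tether fixes the site of C–H activation and tells the 6'-oxygen from the 3'-oxygen. On the point of crowding it is at least as strong as the chosen plan, since no nucleophile has to add beside a di-ortho-substituted aryl group.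
- Against: A2 requires a chromone-3-carboxylic acid built on the same pentaoxygenated ring A, so the ring A problem is kept and a second sequence is added. The bromide of A2 sits between two oxygens, and its aryl ester must survive carbonate above 100 °C next to an electrophilic C2. Once A1 is in hand, the lactone must be opened, the C3 carboxyl removed, and two kinds of protecting group cleaved by two methods.
- Comparison: the chosen route meets the crowding by attaching C1' to an sp carbon. It needs one deprotection after the key step, one type of protecting group, and no carbon that is introduced only to be excised.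

Alternative 2: intramolecular ester Wittig closure at C2=C3.
- Disconnection: the C2=C3 bond. C2 is already present as the carbonyl of an aryl ester and C3 as a phosphorane carbon in ylide A4, 3,5-bis(benzyloxy)-2,4-dimethoxy-6-[2-(triphenyl-λ5-phosphanylidene)acetyl]phenyl 3,6-bis(benzyloxy)-2-methoxybenzoate.
- Forward key step: when A4 is heated in toluene, the ylide carbon adds to the ester carbonyl and the oxaphosphetane collapses with loss of the phosphine oxide. The product is the tetrabenzyl flavone A3, 5,7-bis(benzyloxy)-2-[3,6-bis(benzyloxy)-2-methoxyphenyl]-6,8-dimethoxy-4H-chromen-4-one.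
- For: the closure is neutral. In A3 all four hydroxyls are benzylated, so neither a free phenol nor an alkene geometry has to be considered, and a single hydrogenolysis would take A3 to the target. The regiochemistry is built in. On mildness of the ring-forming step this plan is stronger than an acid-mediated acylation.
- Against: in A4 the carbonyl that must accept the bulky, stabilised ylide belongs to a 2,6-dioxygenated benzoate, the kind of ester that resists addition most. The O-acylation that precedes A4 joins a hindered phenol to a hindered acid chloride. Ring A must first become a hexasubstituted hydroxyacetophenone with its three oxygens differentiated, and must then be brominated and converted into the phosphonium salt. The step count is no lower.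
- Comparison: the chosen route places the bond formation at the uncrowded end of ring C, at a carbon that has no competitor. It pays for this with an acidic step that the benzyl ethers must survive.

Alternative 3: ring B made as a quinone by squarate ring expansion.
- Disconnection: ring B itself, at C5'–C6'. Its six carbons come from a cyclobutenone and an ethynyl group in carbinol A6, 2-[5,7-bis(benzyloxy)-6,8-dimethoxy-4-oxo-4H-chromen-2-yl]-4-ethynyl-4-hydroxy-3-methoxycyclobut-2-en-1-one (racemic).
- Forward key step: in refluxing p-xylene, A6 opens electrocyclically to an alkynyl vinylketene. Its ketene carbon, the later C6', closes onto the alkyne terminus, the later C5', and hydrogen transfer gives quinone A5, 2-[5,7-bis(benzyloxy)-6,8-dimethoxy-4-oxo-4H-chromen-2-yl]-3-methoxy-1,4-benzoquinone.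
- For: the squarate carbons place the 2'-methoxy group between C1' and a quinone carbonyl with no ambiguity. A5 holds ring B as a quinone, a stable masked form of the air-sensitive hydroquinone, and one hydrogenation of A5 at the end would reduce it and remove the benzyl groups. On placing and protecting the ring B oxygens this plan is stronger than the chosen route.
- Against: A6 requires a chromone metallated at C2 to be joined to the squarate. An ethynyl-metal must then add to a cyclobutenedione in the presence of the chromone carbonyl and its electrophilic C2. Terminal alkynes in this rearrangement also partition towards five-membered alkylidene products. The construction of rings A and C remains unsolved and comes on top, so the sequence is the longest of the four.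
- Comparison: the chosen route does not need this regiocontrol, because compound 1 already carries the ring B pattern. It spends its key step on ring C, where the real difficulty lies.

Key step: step 11

## Route

Assumption: the conjugate addition of step 9 may give some E isomer beside the Z isomer drawn for 16 and 17; both would be carried on together, because the acid of step 11 interconverts them.

Step 1
Reactants: 1 2-methoxyhydroquinone (2-methoxybenzene-1,4-diol)
Product: 2 2-methoxy-1,4-bis(methoxymethoxy)benzene
Conditions: MOMCl (2.5 equiv), i-Pr2NEt (3 equiv), CH2Cl2, 0 °C to rt, argon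
Reagents that add atoms: chloromethyl methyl ether, COCCl
Why: O-Alkylation of both phenols by the reactive α-chloro ether under a hindered amine base (Williamson-type acetal formation); the methoxymethyl ethers are the ortho-directing groups for step 2, and the mild, oxygen-free conditions spare the hydroquinone.

Step 2
Reactants: 2 2-methoxy-1,4-bis(methoxymethoxy)benzene
Product: 5 3,6-dihydroxy-2-methoxybenzaldehyde, via aryllithium 3 (not isolated), via bis-MOM aldehyde 4 (not isolated)
Conditions: n-BuLi (1.2 equiv), TMEDA, THF, 0 °C; DMF, 0 °C to rt; then 3 M aq HCl, MeOH, 50 °C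
Reagents that add atoms: N,N-dimethylformamide, CN(C)C=O
Why: Directed ortho-metalation; the ring CH between the methoxy and a methoxymethoxy group is the only one flanked by two coordinating oxygens and should be lithiated first, as in 1,2,4-trialkoxybenzenes. Formylation of aryllithium 3 with DMF gives aldehyde 4, whose two acetals are cleaved by transacetalisation in the acidic methanol work-up.

Step 3
Reactants: 5 3,6-dihydroxy-2-methoxybenzaldehyde
Product: 6 3,6-bis(benzyloxy)-2-methoxybenzaldehyde
Conditions: BnBr (2.4 equiv), K2CO3, DMF, 50 °C, argon
Reagents that add atoms: benzyl bromide, BrCc1ccccc1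
Why: Williamson ether synthesis on both phenols; the hydroxyl hydrogen-bonded to the aldehyde is the slower one and is driven to completion by warming in DMF. Benzyl ethers are inert to every later step before the final hydrogenolysis.

Step 4
Reactants: 6 3,6-bis(benzyloxy)-2-methoxybenzaldehyde
Product: 7 1,4-bis(benzyloxy)-2-(2,2-dibromoethenyl)-3-methoxybenzene
Conditions: CBr4 (2 equiv), PPh3 (4 equiv), CH2Cl2, 0 °C
Reagents that add atoms: carbon tetrabromide, BrC(Br)(Br)Br
Why: First stage of the Corey–Fuchs homologation (dibromo-olefination with Ph3P=CBr2); the small ylide reacts with di-ortho-substituted benzaldehydes, and 6 has no other electrophilic site.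

Step 5
Reactants: 7 1,4-bis(benzyloxy)-2-(2,2-dibromoethenyl)-3-methoxybenzene; 8 methyl chloroformate
Product: 10 methyl 3-[3,6-bis(benzyloxy)-2-methoxyphenyl]prop-2-ynoate, via lithium acetylide 9 (not isolated)
Conditions: n-BuLi (2.1 equiv), THF, −78 °C; then 8 (1.5 equiv), −78 to 0 °C
Reagents that add atoms: none
Why: Second stage of the Corey–Fuchs reaction: bromine–lithium exchange, loss of LiBr with 1,2-shift and deprotonation give acetylide 9, which is acylated by the chloroformate. At −78 °C the exchange is far faster than benzylic deprotonation of the benzyl ethers.

Step 6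
Reactants: 11 2,6-dimethoxyphenol (syringol)
Product: 12 2-(benzyloxy)-1,3-dimethoxybenzene
Conditions: BnBr (1.2 equiv), K2CO3, DMF, 60 °C
Reagents that add atoms: benzyl bromide, BrCc1ccccc1
Why: Williamson ether synthesis; the phenoxide between two methoxy groups is hindered but alkylates cleanly with a primary benzylic halide in DMF.

Step 7
Reactants: 12 2-(benzyloxy)-1,3-dimethoxybenzene
Product: 13 3-(benzyloxy)-1,5-dibromo-2,4-dimethoxybenzene
Conditions: NBS (2.1 equiv), MeCN, 0 °C to rt, dark
Reagents that add atoms: N-bromosuccinimide, O=C1CCC(=O)N1Br
Why: Electrophilic aromatic bromination; in 1,2,3-trialkoxybenzenes the twisted central alkoxy group donates least, so each bromine should enter para to one outer methoxy group and ortho to the other. The carbon between the two bromines, para to the benzyloxy group, stays free and is the future C4a.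

Step 8
Reactants: 13 3-(benzyloxy)-1,5-dibromo-2,4-dimethoxybenzene
Product: 15 5-(benzyloxy)-4,6-dimethoxybenzene-1,3-diol, via bis(pinacolboronate) 14 (not isolated)
Conditions: B2pin2 (2.6 equiv), KOAc, Pd(dppf)Cl2 (5 mol%), 1,4-dioxane, 90 °C; then 30% aq H2O2, NaOH, THF/H2O, 0 °C, argon
Reagents that add atoms: hydrogen peroxide, OO
Why: Miyaura borylation (oxidative addition of each C–Br bond to zerovalent palladium, acetate-assisted transmetalation with the diboron, reductive elimination), followed by hydroperoxide oxidation of both C–B bonds with aryl migration from boron to oxygen. The benzyl and methyl ethers are inert to both stages.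

Step 9
Reactants: 15 5-(benzyloxy)-4,6-dimethoxybenzene-1,3-diol; 10 methyl 3-[3,6-bis(benzyloxy)-2-methoxyphenyl]prop-2-ynoate
Product: 16 methyl (Z)-3-[3-(benzyloxy)-5-hydroxy-2,4-dimethoxyphenoxy]-3-[3,6-bis(benzyloxy)-2-methoxyphenyl]prop-2-enoate
Conditions: K2CO3 (1.2 equiv), DMF, 70 °C, argon, diol in 2.5-fold excess; then cold 1 M aq HCl to pH 5; surplus diol recovered by chromatography
Reagents that add atoms: none
Why: Base-mediated oxa-Michael addition of the mono-phenoxide of 15 to the alkynoate; anti addition across the triple bond should place the aryloxy group cis to the ester (Z). The sp carbon keeps the two ortho substituents of ring B out of the path of the nucleophile, the crowded acceptor favours attack through oxygen over attack through the ring carbon, and the excess of the symmetric diol suppresses double addition.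

Step 10
Reactants: 16 methyl (Z)-3-[3-(benzyloxy)-5-hydroxy-2,4-dimethoxyphenoxy]-3-[3,6-bis(benzyloxy)-2-methoxyphenyl]prop-2-enoate
Product: 17 (Z)-3-[3-(benzyloxy)-5-hydroxy-2,4-dimethoxyphenoxy]-3-[3,6-bis(benzyloxy)-2-methoxyphenyl]prop-2-enoic acid
Conditions: LiOH·H2O (5 equiv), THF/MeOH/H2O, 50 °C; then 1 M aq HCl to pH 3, 0 °C
Reagents that add atoms: lithium hydroxide, [Li+].[OH-]
Why: Saponification of the methyl ester; the β-carbon is shielded by ring B and carries an electron-rich aryloxy group, a poor leaving group, so hydroxide should attack the ester carbonyl and not displace the ether. The benzyl ethers and the phenoxide are indifferent to aqueous base under argon.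

Step 11
Reactants: 17 (Z)-3-[3-(benzyloxy)-5-hydroxy-2,4-dimethoxyphenoxy]-3-[3,6-bis(benzyloxy)-2-methoxyphenyl]prop-2-enoic acid
Product: 19 7-(benzyloxy)-2-[3,6-bis(benzyloxy)-2-methoxyphenyl]-5-hydroxy-6,8-dimethoxy-4H-chromen-4-one, via mixed trifluoroacetic anhydride 18 (not isolated)
Conditions: TFAA (2.5 equiv), CH2Cl2, 0 °C to rt; then sat. aq NaHCO3, MeOH, rt
Reagents that add atoms: none
Why: TFAA converts the acid into mixed anhydride 18, and the trifluoroacetic acid set free assists its ionisation to an acyl cation that is stabilised through the C2=C3 bond by the lone pair of O1. The only unsubstituted carbon of ring A, the future C4a, lies ortho to O1 and to the free C5 hydroxyl and para to the C7 benzyloxy group; it attacks the acyl carbon in an intramolecular Friedel–Crafts acylation, and loss of the proton leaves the 5-hydroxyl hydrogen-bonded to the new C4 carbonyl. The closest known reaction type is the anhydride- or acid-chloride-mediated cyclisation of 3-aryloxycinnamic acids to flavones, together with the TFAA-mediated closure of 2-aryloxybenzoic acids to xanthones. Ring C closes through a six-membered transition state, exo with respect to the C–O multiple bond of the acyl electrophile (6-exo-trig on the anhydride carbonyl, 6-exo-dig on the free acyl cation). No stereocentre is formed; the closure needs the Z geometry, and since the push–pull alkene is protonated reversibly at C3 in the acidic medium, any E isomer is fed into the reactive form. Regiochemistry needs no control because ring A has one CH; intramolecular O-acylation of the C5 hydroxyl would need an eight-membered ring, and any trifluoroacetate put on that hydroxyl by the reagent is cleaved in the bicarbonate–methanol work-up. The benzyl ethers should tolerate anhydrous trifluoroacetic acid at room temperature for the short reaction time, and ring B offers no competing carbon nucleophile because both positions ortho to C1' are substituted.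

Step 12
Reactants: 19 7-(benzyloxy)-2-[3,6-bis(benzyloxy)-2-methoxyphenyl]-5-hydroxy-6,8-dimethoxy-4H-chromen-4-one
Product: 20 5,7,3',6'-tetrahydroxy-6,8,2'-trimethoxyflavone
Conditions: H2 (1 atm), 10% Pd/C, EtOAc/MeOH, rt; filtration and concentration under argon
Reagents that add atoms: none
Why: Catalytic hydrogenolysis of the three aryl benzyl ethers; methyl ethers are untouched, and at atmospheric pressure the conjugated C2=C3 bond of a flavone is reduced much more slowly than O-benzyl bonds are cleaved. Air is excluded because ring B is now a hydroquinone.

## Compound list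

1 | 2-methoxyhydroquinone (2-methoxybenzene-1,4-diol) | COc1cc(O)ccc1O | starting material
2 | 2-methoxy-1,4-bis(methoxymethoxy)benzene | COCOc1ccc(OCOC)c(OC)c1 | intermediate
3 | [2-methoxy-3,6-bis(methoxymethoxy)phenyl]lithium | [Li]c1c(OC)c(OCOC)ccc1OCOC | intermediate
4 | 2-methoxy-3,6-bis(methoxymethoxy)benzaldehyde | O=Cc1c(OC)c(OCOC)ccc1OCOC | intermediate
5 | 3,6-dihydroxy-2-methoxybenzaldehyde | O=Cc1c(OC)c(O)ccc1O | intermediate
6 | 3,6-bis(benzyloxy)-2-methoxybenzaldehyde | O=Cc1c(OC)c(OCc2ccccc2)ccc1OCc1ccccc1 | intermediate
7 | 1,4-bis(benzyloxy)-2-(2,2-dibromoethenyl)-3-methoxybenzene | BrC(Br)=Cc1c(OC)c(OCc2ccccc2)ccc1OCc1ccccc1 | intermediate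
8 | methyl chloroformate | COC(=O)Cl | starting material
9 | {[3,6-bis(benzyloxy)-2-methoxyphenyl]ethynyl}lithium | [Li]C#Cc1c(OC)c(OCc2ccccc2)ccc1OCc1ccccc1 | intermediate
10 | methyl 3-[3,6-bis(benzyloxy)-2-methoxyphenyl]prop-2-ynoate | COC(=O)C#Cc1c(OC)c(OCc2ccccc2)ccc1OCc1ccccc1 | intermediate
11 | 2,6-dimethoxyphenol (syringol) | COc1cccc(OC)c1O | starting material
12 | 2-(benzyloxy)-1,3-dimethoxybenzene | COc1cccc(OC)c1OCc1ccccc1 | intermediate
13 | 3-(benzyloxy)-1,5-dibromo-2,4-dimethoxybenzene | COc1c(Br)cc(Br)c(OC)c1OCc1ccccc1 | intermediate
14 | 2,2'-[5-(benzyloxy)-4,6-dimethoxy-1,3-phenylene]bis(4,4,5,5-tetramethyl-1,3,2-dioxaborolane) | COc1c(B2OC(C)(C)C(C)(C)O2)cc(B2OC(C)(C)C(C)(C)O2)c(OC)c1OCc1ccccc1 | intermediate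
15 | 5-(benzyloxy)-4,6-dimethoxybenzene-1,3-diol | COc1c(O)cc(O)c(OC)c1OCc1ccccc1 | intermediate
16 | methyl (Z)-3-[3-(benzyloxy)-5-hydroxy-2,4-dimethoxyphenoxy]-3-[3,6-bis(benzyloxy)-2-methoxyphenyl]prop-2-enoate | COC(=O)/C=C(\Oc1cc(O)c(OC)c(OCc2ccccc2)c1OC)c1c(OC)c(OCc2ccccc2)ccc1OCc1ccccc1 | intermediate
17 | (Z)-3-[3-(benzyloxy)-5-hydroxy-2,4-dimethoxyphenoxy]-3-[3,6-bis(benzyloxy)-2-methoxyphenyl]prop-2-enoic acid | OC(=O)/C=C(\Oc1cc(O)c(OC)c(OCc2ccccc2)c1OC)c1c(OC)c(OCc2ccccc2)ccc1OCc1ccccc1 | intermediate
18 | (Z)-3-[3-(benzyloxy)-5-hydroxy-2,4-dimethoxyphenoxy]-3-[3,6-bis(benzyloxy)-2-methoxyphenyl]prop-2-enoic trifluoroacetic anhydride | O=C(OC(=O)C(F)(F)F)/C=C(\Oc1cc(O)c(OC)c(OCc2ccccc2)c1OC)c1c(OC)c(OCc2ccccc2)ccc1OCc1ccccc1 | intermediate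
19 | 7-(benzyloxy)-2-[3,6-bis(benzyloxy)-2-methoxyphenyl]-5-hydroxy-6,8-dimethoxy-4H-chromen-4-one | COc1c(OCc2ccccc2)ccc(OCc2ccccc2)c1-c1cc(=O)c2c(O)c(OC)c(OCc3ccccc3)c(OC)c2o1 | intermediate
20 | 5,7,3',6'-tetrahydroxy-6,8,2'-trimethoxyflavone | COc1c(O)ccc(O)c1-c1cc(=O)c2c(O)c(OC)c(O)c(OC)c2o1 | target

## Step count and least certain steps

Total: 12 steps. Longest linear sequence: 9 steps (steps 1 to 5, then 9 to 12). The ring A branch (steps 6 to 8) joins at step 9.

**Step 11 (key step).**
- What may go wrong: the reagent may trifluoroacetylate the C5 hydroxyl before ring closure, which removes the best donor of ring A and slows the acylation. In the E isomer the acyl cation may instead be captured by the 6'-benzyloxy oxygen of ring B, with loss of the benzyl group and lactonisation to a coumarin. Prolonged exposure to trifluoroacetic acid may cleave benzyl ethers.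
- Fallback: it gives up the intramolecular acylation, sets out from 15 and 6, and returns at 19. Acetylation of 15 at its single ring CH (Ac2O, BF3·OEt2, CH2Cl2, rt) should give 1-[4-(benzyloxy)-2,6-dihydroxy-3,5-dimethoxyphenyl]ethan-1-one F1. Claisen–Schmidt condensation of F1 with 6 (KOH, EtOH, rt) should give (E)-1-[4-(benzyloxy)-2,6-dihydroxy-3,5-dimethoxyphenyl]-3-[3,6-bis(benzyloxy)-2-methoxyphenyl]prop-2-en-1-one F2. Oxidative cyclisation of F2 (catalytic I2, DMSO, 110 °C) should give 19. The price is that O1 must then add beside the crowded ring B.

**Step 9.**
- What may go wrong: the conjugate addition may be slow, because the alkyne carries an electron-rich, di-ortho-substituted aryl group. The phenoxide may also react through its lone ring carbon instead of through oxygen, and a second alkynoate may add to the remaining hydroxyl.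
- Fallback: it replaces the conjugate addition by a CuI-catalysed vinyl ether synthesis, sets out from 10, and returns at 16. Hydroiodination of 10 (NaI, AcOH, 80 °C) should give methyl (Z)-3-[3,6-bis(benzyloxy)-2-methoxyphenyl]-3-iodoprop-2-enoate F3. Ullmann-type coupling of F3 with excess 15 (CuI, N,N-dimethylglycine, Cs2CO3, 1,4-dioxane, 90 °C) should give 16 with retention of alkene geometry.

**Step 10.**
- What may go wrong: hydroxide may add to the β-carbon of the vinylogous carbonate and expel the ring A phenoxide, which cleaves the ether made in step 9 instead of the ester.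
- Fallback: it avoids hydroxide altogether, sets out from 7, and returns at 17. Treatment of 7 with n-BuLi and trapping with Boc2O should give tert-butyl 3-[3,6-bis(benzyloxy)-2-methoxyphenyl]prop-2-ynoate F4. Addition of 15 as in step 9 should give tert-butyl (Z)-3-[3-(benzyloxy)-5-hydroxy-2,4-dimethoxyphenoxy]-3-[3,6-bis(benzyloxy)-2-methoxyphenyl]prop-2-enoate F5. Acidolysis of F5 (TFA, CH2Cl2, 0 °C) should give 17, which can be taken into step 11 in the same flask.

**Step 8.**
- What may go wrong: the second borylation may stall, or a boronate ortho to a methoxy group may be lost by protodeboronation. Alkaline peroxide may over-oxidise the electron-rich resorcinol.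
- Fallback: direct hydroxylation of 13 catalysed by Pd2(dba)3 and t-BuXPhos (KOH, 1,4-dioxane/H2O, 100 °C, argon) forms both C–O bonds by reductive elimination, without boron and without peroxide. It sets out from 13 and returns at 15 with no new intermediate.

**Step 12.**
- What may go wrong: C2=C3 may be saturated on prolonged hydrogenation, and the ring B hydroquinone may be oxidised by air to the quinone during filtration.
- Fallback: Lewis-acid debenzylation of 19 with BCl3 and pentamethylbenzene as cation scavenger (CH2Cl2, −78 °C) removes the benzyl groups without hydrogen and leaves the methyl ethers. It sets out from 19 and returns at 20 with no new intermediate.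

## Further compounds

F1 | step 11 | 1-[4-(benzyloxy)-2,6-dihydroxy-3,5-dimethoxyphenyl]ethan-1-one | CC(=O)c1c(O)c(OC)c(OCc2ccccc2)c(OC)c1O
F2 | step 11 | (E)-1-[4-(benzyloxy)-2,6-dihydroxy-3,5-dimethoxyphenyl]-3-[3,6-bis(benzyloxy)-2-methoxyphenyl]prop-2-en-1-one | O=C(/C=C/c1c(OC)c(OCc2ccccc2)ccc1OCc1ccccc1)c1c(O)c(OC)c(OCc2ccccc2)c(OC)c1O
F3 | step 9 | methyl (Z)-3-[3,6-bis(benzyloxy)-2-methoxyphenyl]-3-iodoprop-2-enoate | COC(=O)/C=C(\I)c1c(OC)c(OCc2ccccc2)ccc1OCc1ccccc1
F4 | step 10 | tert-butyl 3-[3,6-bis(benzyloxy)-2-methoxyphenyl]prop-2-ynoate | CC(C)(C)OC(=O)C#Cc1c(OC)c(OCc2ccccc2)ccc1OCc1ccccc1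
F5 | step 10 | tert-butyl (Z)-3-[3-(benzyloxy)-5-hydroxy-2,4-dimethoxyphenoxy]-3-[3,6-bis(benzyloxy)-2-methoxyphenyl]prop-2-enoate | CC(C)(C)OC(=O)/C=C(\Oc1cc(O)c(OC)c(OCc2ccccc2)c1OC)c1c(OC)c(OCc2ccccc2)ccc1OCc1ccccc1
F0 | step 8 | none | none
F0 | step 12 | none | none
A1 | alternative 1 | lactone-bridged protected flavone (chromeno[4,3-b]chromene-6,7-dione core; 5,7-bis(benzyloxy), 6,8-dimethoxy, 2'-methoxy, 3'-methoxymethoxy in flavone numbering) | O=C1Oc2ccc(OCOC)c(OC)c2-c2oc3c(OC)c(OCc4ccccc4)c(OC)c(OCc4ccccc4)c3c(=O)c21
A2 | alternative 1 | 2-bromo-3-methoxy-4-(methoxymethoxy)phenyl 5,7-bis(benzyloxy)-6,8-dimethoxy-4-oxo-4H-chromene-3-carboxylate | O=C(Oc1ccc(OCOC)c(OC)c1Br)c1coc2c(OC)c(OCc3ccccc3)c(OC)c(OCc3ccccc3)c2c1=O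
A3 | alternative 2 | 5,7-bis(benzyloxy)-2-[3,6-bis(benzyloxy)-2-methoxyphenyl]-6,8-dimethoxy-4H-chromen-4-one | COc1c(OCc2ccccc2)ccc(OCc2ccccc2)c1-c1cc(=O)c2c(OCc3ccccc3)c(OC)c(OCc3ccccc3)c(OC)c2o1
A4 | alternative 2 | 3,5-bis(benzyloxy)-2,4-dimethoxy-6-[2-(triphenyl-λ5-phosphanylidene)acetyl]phenyl 3,6-bis(benzyloxy)-2-methoxybenzoate | O=C(C=P(c1ccccc1)(c1ccccc1)c1ccccc1)c1c(OCc2ccccc2)c(OC)c(OCc2ccccc2)c(OC)c1OC(=O)c1c(OC)c(OCc2ccccc2)ccc1OCc1ccccc1
A5 | alternative 3 | 2-[5,7-bis(benzyloxy)-6,8-dimethoxy-4-oxo-4H-chromen-2-yl]-3-methoxy-1,4-benzoquinone | COC1=C(c2cc(=O)c3c(OCc4ccccc4)c(OC)c(OCc4ccccc4)c(OC)c3o2)C(=O)C=CC1=O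
A6 | alternative 3 | 2-[5,7-bis(benzyloxy)-6,8-dimethoxy-4-oxo-4H-chromen-2-yl]-4-ethynyl-4-hydroxy-3-methoxycyclobut-2-en-1-one (racemic) | COC1=C(c2cc(=O)c3c(OCc4ccccc4)c(OC)c(OCc4ccccc4)c(OC)c3o2)C(=O)C1(O)C#C
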